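**Retrosynthetic overview**
1. The strategy rests on the only heterocycle, a 1H-imidazole. Its N1 and C2 carry nothing but hydrogen, and C4 and C5 each carry one CH2-aryl arm. The arms differ only at the para oxygen (OMe against OSO3H).
2. The aryl O-S bond is cut last (sulfation of a free phenol). Until then this phenol travels as a benzyl ether, so the two arms stay distinguishable.
3. The imidazole is opened at C4-C5, N1-C2 and C5-N1. C4-N3-C2 and the benzyloxybenzyl arm come from a C-alkylated TosMIC, C5 and the methoxybenzyl arm from (4-methoxyphenyl)acetaldehyde, and N1 from ammonia.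
4. Each carbon fragment is one step from bought material: alkylation of TosMIC with 4-(benzyloxy)benzyl chloride, and oxidation of 2-(4-methoxyphenyl)ethanol.
5. Ring order: both benzene rings are bought. The imidazole is the only ring made, in step 3, with both arms already attached.

Key step: step 3

Assumption: the target is drawn as the neutral hydrogen sulfate. This is taken to be the same compound as its imidazolium/sulfate inner salt, the form in which it should be isolated.

**Route**

Step 1
Reactants: 1 p-toluenesulfonylmethyl isocyanide (TosMIC); 2 4-(benzyloxy)benzyl chloride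
Product: 3 2-[4-(benzyloxy)phenyl]-1-isocyanoethyl p-tolyl sulfone (racemic)
Conditions: 1 (1.3 equiv), 2 (1.0 equiv), BnEt3NCl (10 mol %), CH2Cl2/30% aq NaOH, 0 °C; crystallise to remove excess 1
Reagents that add atoms: none
Why: This is a phase-transfer C-alkylation of an active methylene, in which the carbanion stabilised by the sulfonyl and isocyano groups displaces chloride from the activated p-alkoxybenzyl chloride by SN2, keeping 2 limiting at 0 °C should suppress a second alkylation, and the new stereocentre is racemic and is destroyed in step 3.

Step 2
Reactants: 4 2-(4-methoxyphenyl)ethanol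
Product: 5 (4-methoxyphenyl)acetaldehyde
Conditions: Dess-Martin periodinane (1.1 equiv), CH2Cl2, 0 °C to rt; cold aq NaHCO3 wash, dry, concentrate below 25 °C, use at once
Reagents that add atoms: none
Why: The Dess-Martin oxidation stops at the aldehyde under near-neutral, water-free conditions, and the short cold work-up without silica should limit enolisation and self-aldol reaction of the sensitive arylacetaldehyde.

Step 3
Reactants: 3 2-[4-(benzyloxy)phenyl]-1-isocyanoethyl p-tolyl sulfone; 5 (4-methoxyphenyl)acetaldehyde; 6 ammonia
Product: 9 4-[4-(benzyloxy)benzyl]-5-(4-methoxybenzyl)-1H-imidazole, via NH-aldimine 7 (not isolated), via 4-tosyl-2-imidazoline 8 (not isolated)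
Conditions: 5 (1.4 equiv, in THF) added over 30 min to 6 (7 M in MeOH, 20 equiv), 0 °C, 45 min; then 3 (1.0 equiv), K2CO3 (2 equiv), 0 °C to rt, 16 h
Reagents that add atoms: none
Why: Aldehyde 5 condenses with the large excess of ammonia to give aldimine 7 (C5=N1), K2CO3 deprotonates 3 at the carbon between the sulfonyl and isocyano groups, and this carbanion adds to the imine carbon to form C4-C5. The nitrogen anion so formed attacks the terminal isocyanide carbon in a 5-endo-dig closure (N1-C2), which after proton transfer gives imidazoline 8, so the ring arises by a stepwise [3+2] cycloaddition. Base-induced 1,2-elimination of p-toluenesulfinate from C4 together with the C5 hydrogen then aromatises the ring to 9. The closest known reaction type is the van Leusen three-component imidazole synthesis, which converts alpha-substituted TosMIC reagents, aldehydes and ammonia into 4,5-disubstituted NH-imidazoles. The two stereocentres of 8 (C4 and C5) form without control and both become sp2 on aromatisation, so no controlling element is needed. The step needs capture of the imine rather than of the aldehyde carbonyl (the oxazole pathway) or of an enol or enamine partner, which is secured by slow addition of 5 to excess ammonia at 0 °C before 3 and base are admitted; ring regiochemistry is not at stake because each arm arrives on its own fragment and the two NH tautomers are one compound.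

Step 4
Reactants: 9 4-[4-(benzyloxy)benzyl]-5-(4-methoxybenzyl)-1H-imidazole
Product: 10 4-(4-hydroxybenzyl)-5-(4-methoxybenzyl)-1H-imidazole
Conditions: H2 (1 atm), 10% Pd/C, MeOH/AcOH (10:1), rt
Reagents that add atoms: none
Why: Catalytic hydrogenolysis of an aryl benzyl ether cleaves only the O-CH2Ph bond, the methyl ether and the ArCH2-imidazole C-C bonds being inert, and AcOH protonates the imidazole so that it should not poison the Pd surface.

Step 5
Reactants: 10 4-(4-hydroxybenzyl)-5-(4-methoxybenzyl)-1H-imidazole
Product: 12 Melanocin F, via N,O-bis-sulfonate 11 (not isolated)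
Conditions: SO3·pyridine (4 equiv), pyridine/DMF, 0 °C to rt; then H2O, 0 °C to rt (pyridine-buffered), 1 h; C18 reversed phase (H2O/MeOH), lyophilise
Reagents that add atoms: sulfur trioxide pyridine complex, [O-]S(=O)(=O)[n+]1ccccc1
Why: In this O-sulfation of a phenol with an amine-SO3 complex, the excess reagent should load both the phenol oxygen and a nucleophilic ring nitrogen to give 11, whose N-S bond (an azole-SO3 adduct, itself a sulfuryl donor) is hydrolysed in weakly acidic to neutral water, where the aryl sulfate monoester is stable, leaving 12 as the inner salt.

**Compound list**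
1 | p-toluenesulfonylmethyl isocyanide (TosMIC) | Cc1ccc(cc1)S(=O)(=O)C[N+]#[C-] | starting material
2 | 4-(benzyloxy)benzyl chloride | ClCc1ccc(OCc2ccccc2)cc1 | starting material
3 | 2-[4-(benzyloxy)phenyl]-1-isocyanoethyl p-tolyl sulfone (racemic) | Cc1ccc(cc1)S(=O)(=O)C(Cc1ccc(OCc2ccccc2)cc1)[N+]#[C-] | intermediate
4 | 2-(4-methoxyphenyl)ethanol | COc1ccc(CCO)cc1 | starting material
5 | (4-methoxyphenyl)acetaldehyde | COc1ccc(CC=O)cc1 | intermediate
6 | ammonia | N | starting material
7 | 2-(4-methoxyphenyl)ethan-1-imine (formed in the flask) | COc1ccc(CC=N)cc1 | intermediate
8 | 4-[4-(benzyloxy)benzyl]-5-(4-methoxybenzyl)-4-tosyl-4,5-dihydro-1H-imidazole (formed in the flask, racemic diastereomer mixture) | COc1ccc(CC2NC=NC2(Cc2ccc(OCc3ccccc3)cc2)S(=O)(=O)c2ccc(C)cc2)cc1 | intermediate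
9 | 4-[4-(benzyloxy)benzyl]-5-(4-methoxybenzyl)-1H-imidazole | COc1ccc(Cc2[nH]cnc2Cc2ccc(OCc3ccccc3)cc2)cc1 | intermediate
10 | 4-(4-hydroxybenzyl)-5-(4-methoxybenzyl)-1H-imidazole | COc1ccc(Cc2[nH]cnc2Cc2ccc(O)cc2)cc1 | intermediate
11 | 4-{[5-(4-methoxybenzyl)-1-sulfo-1H-imidazol-4-yl]methyl}phenyl hydrogen sulfate (formed in the flask as pyridinium salt; either ring nitrogen may carry the sulfo group, one isomer drawn) | COc1ccc(Cc2n(S(=O)(=O)O)cnc2Cc2ccc(OS(=O)(=O)O)cc2)cc1 | intermediate
12 | Melanocin F, 4-{[5-(4-methoxybenzyl)-1H-imidazol-4-yl]methyl}phenyl hydrogen sulfate | COc1ccc(Cc2[nH]cnc2Cc2ccc(OS(=O)(=O)O)cc2)cc1 | target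

**Step count**
Total steps: 5. Longest linear sequence: 4 steps (step 1 or step 2, then steps 3, 4 and 5).

**Steps most likely to fail**

Step 3. The NH-imine of an enolisable arylacetaldehyde may tautomerise, oligomerise or enter aldol-type self-condensation faster than the carbanion traps it. Carbonyl capture may also compete with imine capture.
- The fallback sets out from 5 and 3 and replaces ammonia by a removable primary amine, so that the imine becomes a discrete, fully formed partner.
- Aldehyde 5 is condensed with benzylamine (MgSO4, CH2Cl2, 0 °C) to give N-benzyl-2-(4-methoxyphenyl)ethan-1-imine F1.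
- F1 is taken with 3 and K2CO3 in DMF at room temperature through the two-component van Leusen cycloaddition to give 1-benzyl-4-[4-(benzyloxy)benzyl]-5-(4-methoxybenzyl)-1H-imidazole F2.
- One hydrogenolysis under acidic, more forcing conditions (H2, 4 bar, Pd(OH)2/C, EtOH/AcOH, 50 °C) should remove the O-benzyl and the ring N-benzyl group together. This is the way benzyl-protected tyrosine and histidine side chains are freed.
- The route is rejoined at 10, so step 4 is no longer needed.

Step 5. The ring nitrogen may sequester SO3 and leave O-sulfation incomplete. The sulfate ester may hydrolyse during concentration, and the zwitterion may be hard to separate from inorganic salts.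
- The fallback sets out from 10 and replaces the electrophilic SO3 donor by enzymatic sulfuryl transfer.
- Phenol 10 is incubated with a bacterial aryl sulfotransferase and potassium 4-nitrophenyl sulfate as donor (Tris-glycine buffer, pH 8.9, about 10% acetone, 30 °C).
- The liberated nitrophenol is extracted with EtOAc and the aqueous phase is desalted on C18.
- Only phenolic oxygen is a substrate, and the pH stays where aryl sulfates are stable.
- The route is rejoined directly at 12, and no new compound is made.

Step 2. The neat aldehyde may undergo self-aldol reaction, air oxidation or polymerisation during concentration, so that an ill-defined amount of it would enter the key step.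
- The fallback sets out from 4 and avoids handling the free aldehyde.
- After oxidation (TEMPO/PhI(OAc)2, CH2Cl2), the crude organic phase is shaken with saturated aq NaHSO3/EtOH.
- The aldehyde should be drawn out as crystalline sodium 1-hydroxy-2-(4-methoxyphenyl)ethanesulfonate F3, which is purified by filtration and washing and can be stored.
- Immediately before step 3 the adduct is cleaved with aq Na2CO3/EtOAc at 0 °C, and the dried extract rejoins the route at 5.

**Further compounds**
F1 | step 3 | N-benzyl-2-(4-methoxyphenyl)ethan-1-imine (E) | COc1ccc(C/C=N/Cc2ccccc2)cc1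
F2 | step 3 | 1-benzyl-4-[4-(benzyloxy)benzyl]-5-(4-methoxybenzyl)-1H-imidazole | COc1ccc(Cc2n(Cc3ccccc3)cnc2Cc2ccc(OCc3ccccc3)cc2)cc1
F0 | step 5 | none | none
F3 | step 2 | sodium 1-hydroxy-2-(4-methoxyphenyl)ethanesulfonate (racemic) | COc1ccc(CC(O)S(=O)(=O)[O-])cc1.[Na+]
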